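Ring A, the cross-conjugated dienone (C6–C7(=C14H2)–C8(=O)–C9=C10–C11Me2), is closed last by ring-closing metathesis of a divinyl ketone across C9=C10, the only ring bond flanked by the C8 carbonyl and the quaternary C11. The precursor is a fully substituted ring B whose C6 carries a 1,1-dimethylallyl and a 1-acryloylvinyl arm. Keeping ring A open lets ring B be built on a conformationally mobile monocycle: an Evans aldol/metathesis sequence sets C5, a hydroxyl-directed trans-diaxial bromochlorination sets C2 and C3 while C6 still bears hydrogen, and an Ireland–Claisen rearrangement then installs C11 equatorially, fixing spiro centre C6.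

Key step: step 12

Remark: chamigrene numbering is used throughout (ring B: C1H2, C2 Br, C3 Me/Cl, C4H2, C5 OAc, C6 spiro; ring A: C6, C7 =C14H2, C8 =O, C9=C10, C11 Me2). Aldehyde 5 is assumed to be used at once as a crude solution, because it isomerises to the conjugated enal on storage.

Step 1
Reactants: 1 (R)-4-benzyloxazolidin-2-one; 2 pent-4-enoyl chloride
Product: 3 (R)-4-benzyl-3-(pent-4-enoyl)oxazolidin-2-one
Conditions: n-BuLi, THF, −78 °C; then 2, −78 to 0 °C
Reagents that add atoms: none
Why: N-acylation of the lithiated Evans auxiliary by an acid chloride is fast and clean at −78 °C; no stereocentre is formed.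

Step 2
Reactants: 4 3-methylbut-3-en-1-ol
Product: 5 3-methylbut-3-enal
Conditions: Dess–Martin periodinane, NaHCO3, CH2Cl2, 0 °C
Reagents that add atoms: none
Why: Dess–Martin oxidation under bicarbonate buffer should give the β,γ-unsaturated aldehyde without migration of the double bond into conjugation; no stereocentre is formed.

Step 3
Reactants: 3 (R)-4-benzyl-3-(pent-4-enoyl)oxazolidin-2-one; 5 3-methylbut-3-enal
Product: 7 syn-aldol adduct (R)-4-benzyl-3-[(2R,3S)-2-allyl-3-hydroxy-5-methylhex-5-enoyl]oxazolidin-2-one, via Z-dibutylboron enolate 6 (not isolated)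
Conditions: Bu2BOTf, iPr2NEt, CH2Cl2, −78 to 0 °C; then 5, −78 to 0 °C; H2O2, pH 7 buffer, MeOH
Reagents that add atoms: none
Why: Evans syn-aldol reaction, in which the Z-boron enolate reacts through a Zimmerman–Traxler chair on the face remote from the benzyl group of the (R)-auxiliary, setting the C5 carbinol centre (S) and a provisional C6 centre in a 2,3-syn relationship.

Step 4
Reactants: 7 syn-aldol adduct
Product: 8 (R)-4-benzyl-3-[(1R,6S)-6-hydroxy-4-methylcyclohex-3-ene-1-carbonyl]oxazolidin-2-one (OH cis to the acyl group)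
Conditions: Grubbs II (3 mol%), CH2Cl2 (0.01 M), 40 °C
Reagents that add atoms: none
Why: Ring-closing metathesis of the allyl and methallyl arms closes ring B as the trisubstituted C2=C3 cyclohexene with loss of ethene; the syn-aldol relationship becomes a cis-2-hydroxy acyl arrangement and no stereocentre is touched.

Step 5
Reactants: 8 cis-hydroxy cyclohexene imide
Product: 10 (R)-4-benzyl-3-[(1R,2S,4R,5R)-5-bromo-4-chloro-2-hydroxy-4-methylcyclohexane-1-carbonyl]oxazolidin-2-one (Cl cis to OH; Br trans to Cl), via titanium alkoxide 9 (not isolated)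
Conditions: ClTi(OiPr)3, NBS, CH2Cl2/hexanes, −20 °C, dark
Reagents that add atoms: N-bromosuccinimide O=C1CCC(=O)N1Br; chlorotriisopropoxytitanium CC(C)O[Ti](Cl)(OC(C)C)OC(C)C
Why: Titanium-mediated bromochlorination of an alkenol (NBS as Br+ source, chloride delivered from the titanium alkoxide): in the half-chair with the bulky acyl group equatorial the C5–O bond is axial, so the bromonium forms anti to it and chloride is delivered syn to oxygen at tertiary C3, a pathway in which Markovnikov and Fürst–Plattner (trans-diaxial) demands coincide and which sets C3 (Cl cis to O) and C2 (Br trans to Cl).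

Step 6
Reactants: 10 bromochloro hydroxy imide; 11 3-methylbut-2-en-1-ol (prenol)
Product: 12 3-methylbut-2-en-1-yl (1R,2S,4R,5R)-5-bromo-4-chloro-2-hydroxy-4-methylcyclohexane-1-carboxylate
Conditions: 11, MeMgBr (gives BrMgO-prenyl), CH2Cl2/THF, 0 °C to rt
Reagents that add atoms: none
Why: Transesterification of an aldol-type N-acyloxazolidinone with a bromomagnesium alkoxide (the MeOMgBr method, here with prenol) cleaves the exocyclic acyl–N bond under nearly neutral conditions and returns the auxiliary; C6 is only a placeholder centre that is erased in step 7.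

Step 7
Reactants: 12 prenyl ester
Product: 15 hydroxy acid (1S,2S,4R,5R)-5-bromo-4-chloro-2-hydroxy-4-methyl-1-(2-methylbut-3-en-2-yl)cyclohexane-1-carboxylic acid, via bis-TMS ketene acetal 13 (not isolated), via rearranged bis-TMS ester 14 (not isolated)
Conditions: LDA (2.3 equiv), TMSCl (in situ quench), THF, −78 °C; then 60 °C; 1 M HCl work-up
Reagents that add atoms: none
Why: Ireland–Claisen rearrangement: in situ silylation gives the tetrasubstituted silyl ketene acetal, whose [3,3] shift joins C6 to the prenyl terminus through the chair in which Br, Cl, the C5 silyloxy group and the incoming tertiary group are all equatorial, so C11 should enter trans to the C5 oxygen and cis to bromine, which sets C6; the neutral ketene acetal avoids β-elimination and attack on the C–Br bond.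

Step 8
Reactants: 15 hydroxy acid
Product: 16 (1S,2S,4R,5R)-2-acetoxy-5-bromo-4-chloro-4-methyl-1-(2-methylbut-3-en-2-yl)cyclohexane-1-carboxylic acid
Conditions: Ac2O, pyridine, DMAP (cat.), CH2Cl2, rt; then H2O/THF
Reagents that add atoms: acetic anhydride CC(=O)OC(C)=O
Why: DMAP-catalysed acetylation of the hindered secondary alcohol; the mixed anhydride formed at the carboxyl group is hydrolysed on aqueous work-up and no stereocentre is affected.

Step 9
Reactants: 16 acetoxy acid
Product: 18 methyl ketone (1S,2S,4R,5R)-2-acetyl-4-bromo-5-chloro-5-methyl-2-(2-methylbut-3-en-2-yl)cyclohexyl acetate, via acid chloride 17 (not isolated)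
Conditions: (COCl)2, DMF (cat.), CH2Cl2, 0 °C to rt; evaporate; MeZnCl, Pd(PPh3)4 (5 mol%), THF, 0 °C to rt
Reagents that add atoms: methylzinc chloride C[Zn]Cl
Why: Acid chloride formation followed by Negishi acylation with methylzinc chloride and Pd(0) should give the methyl ketone (C7 with C14 as its methyl) without over-addition and without touching the acetate, the alkyl halides or the vinyl group.

Step 10
Reactants: 18 methyl ketone
Product: 20 enol triflate (1S,2S,4R,5R)-4-bromo-5-chloro-5-methyl-2-(2-methylbut-3-en-2-yl)-2-[1-(trifluoromethylsulfonyloxy)vinyl]cyclohexyl acetate, via potassium enolate 19 (not isolated)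
Conditions: KHMDS (1.1 equiv), PhNTf2, THF, −78 °C
Reagents that add atoms: N-phenylbis(trifluoromethanesulfonimide) O=S(=O)(N(c1ccccc1)S(=O)(=O)C(F)(F)F)C(F)(F)F
Why: Because C6 is quaternary only the methyl group can enolise, so the kinetic potassium enolate forms regiospecifically and is O-sulfonylated to the 1,1-disubstituted vinyl triflate (enol triflate formation).

Step 11
Reactants: 20 enol triflate; 21 tributyl(vinyl)stannane
Product: 22 divinyl ketone (1S,2R,4R,5R)-4-bromo-5-chloro-5-methyl-2-(2-methylbut-3-en-2-yl)-2-(3-oxopenta-1,4-dien-2-yl)cyclohexyl acetate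
Conditions: Pd(PPh3)4 (5 mol%), LiCl, CO (3 atm), THF, 55 °C
Reagents that add atoms: carbon monoxide [C-]#[O+]
Why: Carbonylative Stille coupling: oxidative addition of the vinyl triflate, CO insertion to an acyl-palladium species (CO becomes C8), LiCl-assisted transmetallation from the vinylstannane and reductive elimination give the cross-conjugated divinyl ketone, with CO pressure suppressing direct coupling.

Step 12
Reactants: 22 divinyl ketone
Product: 23 CNP0161807.1, (2R,3R,5S,6R)-5-acetoxy-2-bromo-3-chlorochamigra-7(14),9-dien-8-one (chamigrene numbering)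
Conditions: Hoveyda–Grubbs II (10 mol%), PhMe (0.005 M), 80 °C
Reagents that add atoms: none
Why: Ring-closing olefin metathesis (Ru alkylidene, [2+2]/retro-[2+2] cycles): the catalyst loads on one monosubstituted vinyl group, adds across the other and releases ethene, as is well precedented for cyclohexenone formation from acryloyl/alkenyl pairs on quaternary carbons. Ring A is closed by forming the endocyclic C9=C10 double bond, a six-membered RCM in which the cis geometry is enforced by the ring. No stereocentre is formed, and C2, C3, C5 and C6 are spectators. The step needs chemoselectivity among three alkenes: the 1,1-disubstituted, conjugated C7=C14 methylene is a poor metathesis partner and could only give a three- or four-membered ring, so only the C9 and C10 vinyl termini should react. The vicinal quaternary carbons C6 and C11 hold both arms close (Thorpe–Ingold), which favours cyclisation over oligomerisation at high dilution, and a phosphine-free Hoveyda–Grubbs catalyst at 80 °C is chosen for the slow-loading electron-poor and neopentyl olefins.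

Compound list
1 | (R)-4-benzyloxazolidin-2-one | O=C1OC[C@@H](Cc2ccccc2)N1 | starting material
2 | pent-4-enoyl chloride | C=CCCC(=O)Cl | starting material
3 | (R)-4-benzyl-3-(pent-4-enoyl)oxazolidin-2-one | C=CCCC(=O)N1C(=O)OC[C@H]1Cc1ccccc1 | intermediate
4 | 3-methylbut-3-en-1-ol | C=C(C)CCO | starting material
5 | 3-methylbut-3-enal | C=C(C)CC=O | intermediate
6 | Z-dibutylboron enolate of 3 | C=CC/C=C(\OB(CCCC)CCCC)N1C(=O)OC[C@H]1Cc1ccccc1 | intermediate (not isolated)
7 | (R)-4-benzyl-3-[(2R,3S)-2-allyl-3-hydroxy-5-methylhex-5-enoyl]oxazolidin-2-one | C=CC[C@@H](C(=O)N1C(=O)OC[C@H]1Cc1ccccc1)[C@@H](O)CC(C)=C | intermediate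
8 | (R)-4-benzyl-3-[(1R,6S)-6-hydroxy-4-methylcyclohex-3-ene-1-carbonyl]oxazolidin-2-one | O=C(N1C(=O)OC[C@H]1Cc1ccccc1)[C@@H]1CC=C(C)C[C@@H]1O | intermediate
9 | chlorodiisopropoxytitanium alkoxide of 8 | O=C(N1C(=O)OC[C@H]1Cc1ccccc1)[C@@H]1CC=C(C)C[C@@H]1O[Ti](Cl)(OC(C)C)OC(C)C | intermediate (not isolated)
10 | (R)-4-benzyl-3-[(1R,2S,4R,5R)-5-bromo-4-chloro-2-hydroxy-4-methylcyclohexane-1-carbonyl]oxazolidin-2-one | O=C(N1C(=O)OC[C@H]1Cc1ccccc1)[C@@H]1C[C@@H](Br)[C@](C)(Cl)C[C@@H]1O | intermediate
11 | 3-methylbut-2-en-1-ol (prenol) | CC(C)=CCO | starting material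
12 | 3-methylbut-2-en-1-yl (1R,2S,4R,5R)-5-bromo-4-chloro-2-hydroxy-4-methylcyclohexane-1-carboxylate | CC(C)=CCOC(=O)[C@@H]1C[C@@H](Br)[C@](C)(Cl)C[C@@H]1O | intermediate
13 | bis(trimethylsilyl) ketene acetal of 12 (C5–OTMS) | CC(C)=CCOC(O[Si](C)(C)C)=C1C[C@@H](Br)[C@](C)(Cl)C[C@@H]1O[Si](C)(C)C | intermediate (not isolated)
14 | trimethylsilyl ester of 15 with C5–OTMS | C=CC(C)(C)[C@@]1(C(=O)O[Si](C)(C)C)C[C@@H](Br)[C@](C)(Cl)C[C@@H]1O[Si](C)(C)C | intermediate (not isolated)
15 | (1S,2S,4R,5R)-5-bromo-4-chloro-2-hydroxy-4-methyl-1-(2-methylbut-3-en-2-yl)cyclohexane-1-carboxylic acid (dimethylallyl cis to Br, trans to OH) | C=CC(C)(C)[C@@]1(C(=O)O)C[C@@H](Br)[C@](C)(Cl)C[C@@H]1O | intermediate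
16 | (1S,2S,4R,5R)-2-acetoxy-5-bromo-4-chloro-4-methyl-1-(2-methylbut-3-en-2-yl)cyclohexane-1-carboxylic acid | C=CC(C)(C)[C@@]1(C(=O)O)C[C@@H](Br)[C@](C)(Cl)C[C@@H]1OC(C)=O | intermediate
17 | acid chloride of 16 | C=CC(C)(C)[C@@]1(C(=O)Cl)C[C@@H](Br)[C@](C)(Cl)C[C@@H]1OC(C)=O | intermediate (not isolated)
18 | (1S,2S,4R,5R)-2-acetyl-4-bromo-5-chloro-5-methyl-2-(2-methylbut-3-en-2-yl)cyclohexyl acetate | C=CC(C)(C)[C@@]1(C(C)=O)C[C@@H](Br)[C@](C)(Cl)C[C@@H]1OC(C)=O | intermediate
19 | potassium enolate of 18 | C=CC(C)(C)[C@@]1(C(=C)[O-])C[C@@H](Br)[C@](C)(Cl)C[C@@H]1OC(C)=O.[K+] | intermediate (not isolated)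
20 | (1S,2S,4R,5R)-4-bromo-5-chloro-5-methyl-2-(2-methylbut-3-en-2-yl)-2-[1-(trifluoromethylsulfonyloxy)vinyl]cyclohexyl acetate | C=CC(C)(C)[C@@]1(C(=C)OS(=O)(=O)C(F)(F)F)C[C@@H](Br)[C@](C)(Cl)C[C@@H]1OC(C)=O | intermediate
21 | tributyl(vinyl)stannane | C=C[Sn](CCCC)(CCCC)CCCC | starting material
22 | (1S,2R,4R,5R)-4-bromo-5-chloro-5-methyl-2-(2-methylbut-3-en-2-yl)-2-(3-oxopenta-1,4-dien-2-yl)cyclohexyl acetate | C=CC(C)(C)[C@@]1(C(=C)C(=O)C=C)C[C@@H](Br)[C@](C)(Cl)C[C@@H]1OC(C)=O | intermediate
23 | CNP0161807.1, (2R,3R,5S,6R)-5-acetoxy-2-bromo-3-chlorochamigra-7(14),9-dien-8-one | C=C1C(=O)C=CC(C)(C)[C@]12C[C@@H](Br)[C@](C)(Cl)C[C@@H]2OC(C)=O | target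

Total step count: 12. Longest linear sequence: 11 (steps 1 and 3–12, from 1).

Steps most likely to fail

Step 7. The sigmatropic shift has to join two fully substituted carbons, so it may stall, and during enolisation β-elimination of the C5 oxygen or dehydrohalogenation by the amide base may compete with silylation. Fallback, from 12 back to 15: the rearrangement is moved to the aldehyde oxidation level, where no strong base is needed. The alcohol of 12 is silylated (TESOTf, 2,6-lutidine) to the TES ether F3. DIBAL-H at −78 °C reduces the ester to the cyclohexanecarbaldehyde F4. Heating F4 with prenol 11 and a trace of acid with removal of water forms the prenyl enol ether, which undergoes a thermal aliphatic Claisen rearrangement to the α-quaternary aldehyde F5, with the same equatorial preference for the incoming group. Pinnick oxidation gives the TES-protected acid F6, and HF·pyridine removes the silyl group to give 15.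

Step 5. Facial selectivity in the opening of the bromonium ion may be incomplete, and transannular attack of the C5 oxygen may compete with chloride delivery. Fallback, from 8 back to 10: the oxygen nucleophile is made the deliberate intramolecular partner. Compound 8 is converted (Boc2O, DMAP) into the tert-butyl carbonate F1. NBS then triggers a bromocarbonate cyclisation of the Bartlett type: the carbonate oxygen, held on the face of C5–O, opens the bromonium at tertiary C3, giving the bicyclic 1,3-carbonate F2 with bromine anti at C2 and loss of isobutene. TiCl4 in CH2Cl2 then ionises the tertiary C3–O bond with anchimeric assistance from the anti bromine; chloride returns at C3 with overall retention, and CO2 is lost on work-up to give 10.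

Step 12. Loading of the catalyst onto either the electron-poor or the neopentyl vinyl group may be slow, so catalyst decay and intermolecular metathesis may outrun ring closure. Fallback, from 20 back to 23: ring A is closed instead by an aldol condensation that forms the same C9=C10 bond. Carbonylative Stille coupling of 20 with tetramethyltin gives the methyl enone F7. Selective ozonolysis of the electron-richer monosubstituted vinyl group (O3, CH2Cl2/pyridine, −78 °C; Me2S) gives the non-enolisable neopentyl aldehyde F8. Intramolecular aldol condensation of the methyl ketone onto this aldehyde (dibenzylammonium trifluoroacetate, benzene, 50 °C) closes the six-membered enone to give 23.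

Further compounds
F1 | step 5 | tert-butyl carbonate of 8 | O=C(N1C(=O)OC[C@H]1Cc1ccccc1)[C@@H]1CC=C(C)C[C@@H]1OC(=O)OC(C)(C)C
F2 | step 5 | bicyclic C3,C5-carbonate with C2 bromide (Br anti to C3–O) | O=C(N1C(=O)OC[C@H]1Cc1ccccc1)[C@@H]1C[C@@H](Br)[C@@]2(C)C[C@@H]1OC(=O)O2
F3 | step 7 | triethylsilyl ether of 12 | CC(C)=CCOC(=O)[C@@H]1C[C@@H](Br)[C@](C)(Cl)C[C@@H]1O[Si](CC)(CC)CC
F4 | step 7 | 5-bromo-4-chloro-4-methyl-2-(triethylsilyloxy)cyclohexane-1-carbaldehyde | O=C[C@@H]1C[C@@H](Br)[C@](C)(Cl)C[C@@H]1O[Si](CC)(CC)CC
F5 | step 7 | 5-bromo-4-chloro-4-methyl-1-(2-methylbut-3-en-2-yl)-2-(triethylsilyloxy)cyclohexane-1-carbaldehyde | C=CC(C)(C)[C@@]1(C=O)C[C@@H](Br)[C@](C)(Cl)C[C@@H]1O[Si](CC)(CC)CC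
F6 | step 7 | triethylsilyl ether of 15 | C=CC(C)(C)[C@@]1(C(=O)O)C[C@@H](Br)[C@](C)(Cl)C[C@@H]1O[Si](CC)(CC)CC
F7 | step 12 | methyl enone: 4-bromo-5-chloro-5-methyl-2-(2-methylbut-3-en-2-yl)-2-(3-oxobut-1-en-2-yl)cyclohexyl acetate | C=CC(C)(C)[C@@]1(C(=C)C(C)=O)C[C@@H](Br)[C@](C)(Cl)C[C@@H]1OC(C)=O
F8 | step 12 | keto aldehyde: 4-bromo-5-chloro-5-methyl-2-(2-methyl-1-oxopropan-2-yl)-2-(3-oxobut-1-en-2-yl)cyclohexyl acetate | O=CC(C)(C)[C@@]1(C(=C)C(C)=O)C[C@@H](Br)[C@](C)(Cl)C[C@@H]1OC(C)=O
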